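Ring B (C1 = ether carbon, C2/C6 = hydroxyl carbons, C4 = chain carbon) is not brought in but made last. Its segment C6–C1–C2–C3 carries oxygen on C6, C1 and C2 just as a 2-aryloxyacetoacetate does. C4 and C5 correspond to the two carbons of an alkyne. The precursor therefore has a 1-methoxy-1,3-bis(silyloxy)butadiene on one ring A oxygen and a methyl alk-2-ynoate at the far end of the twelve-methylene chain on the same ring. A single thermal [4+2] cycloaddition at high dilution forms C3–C4 and C5–C6, aromatises to ring B and closes the 20-membered ring. The activating ester on C5 is afterwards lost by hydrolysis and decarboxylation.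

Key step: step 8

Remarks on the chemistry
- The target has no stereocentre. Compound 13 is racemic and enolisable, 14 is a mixture of ketene acetal geometries, and 15 has one uncontrolled acetal carbon. All three elements vanish when ring B becomes aromatic.
- Assumption: 1 is taken as a catalogue compound. Its two ring A oxygens are already differentiated, so no selective demethylation is needed.
- The chain and its leaving group arrive in one coupling with 3.
- Handling of the precursor: 14 is made without amide base, which an ynoate would not survive, and it is never chromatographed. It is cyclised in the presence of a neutral silyl donor. Aromatisation releases methanol, and at millimolar concentration that methanol, like trace water, could otherwise destroy unreacted ketene acetal.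

Step 1
Reactants: 1 3-bromo-5-methoxyphenol
Product: 2 1-bromo-3-methoxy-5-(methoxymethoxy)benzene
Conditions: MOMCl, iPr2NEt, CH2Cl2, 0 °C to rt
Reagents that add atoms: chloromethyl methyl ether, COCCl
Why: Williamson-type O-alkylation of the phenol with the reactive α-chloro ether gives a MOM acetal that tolerates Grignard, acetylide and butyllithium chemistry yet falls to mild acid without harm to an ynoate.

Step 2
Reactants: 2 1-bromo-3-methoxy-5-(methoxymethoxy)benzene; 3 1,12-dibromododecane
Product: 5 1-(12-bromododecyl)-3-methoxy-5-(methoxymethoxy)benzene, via aryl Grignard reagent 4 (not isolated)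
Conditions: Mg, THF, reflux; then added slowly to 3 (3 equiv), Li2CuCl4 (5 mol %), THF, 0 °C to rt
Reagents that add atoms: magnesium, [Mg] (stays only in 4)
Why: The copper-catalysed cross-coupling of an aryl Grignard reagent with a primary alkyl bromide (Kochi coupling) is reliable, and slow inverse addition to an excess of symmetrical 3 (surplus recovered) should suppress double arylation.

Step 3
Reactants: 5 1-(12-bromododecyl)-3-methoxy-5-(methoxymethoxy)benzene; 6 lithium acetylide–ethane-1,2-diamine complex
Product: 7 1-methoxy-3-(methoxymethoxy)-5-(tetradec-13-yn-1-yl)benzene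
Conditions: 6 (1.5 equiv), DMSO, 10 °C to rt
Reagents that add atoms: none
Why: SN2 displacement of a primary bromide by lithium acetylide in DMSO is the standard terminal alkyne synthesis, and both aryl ethers are inert to it.

Step 4
Reactants: 7 1-methoxy-3-(methoxymethoxy)-5-(tetradec-13-yn-1-yl)benzene; 8 methyl chloroformate
Product: 10 methyl 15-[3-methoxy-5-(methoxymethoxy)phenyl]pentadec-2-ynoate, via lithium alkynide 9 (not isolated)
Conditions: n-BuLi (1.05 equiv), THF, −78 °C; then 8, −78 to 0 °C
Reagents that add atoms: n-butyllithium, [Li]CCCC (lithium stays only in 9)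
Why: Deprotonation of the terminal alkyne is far faster than directed ortho-lithiation at −78 °C, and acylation of an alkynide with a chloroformate is the standard alk-2-ynoate synthesis.

Step 5
Reactants: 10 methyl 15-[3-methoxy-5-(methoxymethoxy)phenyl]pentadec-2-ynoate
Product: 11 methyl 15-(3-hydroxy-5-methoxyphenyl)pentadec-2-ynoate
Conditions: p-TsOH·H2O (cat.), MeOH, 50 °C
Reagents that add atoms: none
Why: Acid-catalysed transacetalisation to methanol cleaves the phenolic MOM ether, the non-nucleophilic sulfonic acid avoids hydrohalogenation of the ynoate, and methanol matches the ester.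

Step 6
Reactants: 11 methyl 15-(3-hydroxy-5-methoxyphenyl)pentadec-2-ynoate; 12 methyl 2-chloro-3-oxobutanoate
Product: 13 methyl 15-{3-methoxy-5-[(1-methoxy-1,3-dioxobutan-2-yl)oxy]phenyl}pentadec-2-ynoate
Conditions: 12 (1.1 equiv), K2CO3, acetone, reflux
Reagents that add atoms: none
Why: Williamson ether synthesis at the doubly activated chloride of a 2-chloroacetoacetate is a known route to 2-aryloxyacetoacetates and should outpace conjugate addition to the β-alkyl ynoate under weak base; the new stereocentre arises racemic, is labile by enolisation and is erased in step 7.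

Step 7
Reactants: 13 methyl 15-{3-methoxy-5-[(1-methoxy-1,3-dioxobutan-2-yl)oxy]phenyl}pentadec-2-ynoate
Product: 14 methyl 15-(3-methoxy-5-{[1-methoxy-1,3-bis(trimethylsilyloxy)buta-1,3-dien-2-yl]oxy}phenyl)pentadec-2-ynoate
Conditions: Me3SiOSO2CF3 (2.4 equiv), Et3N (3 equiv), Et2O, 0 °C to rt; ammonium salt layer removed under Ar, concentrated, used crude
Reagents that add atoms: trimethylsilyl trifluoromethanesulfonate, C[Si](C)(C)OS(=O)(=O)C(F)(F)F
Why: Soft enolisation with the silyl triflate–amine pair is known to turn acetoacetates in one pot into 1-alkoxy-1,3-bis(silyloxy)butadienes (α-enolisation, then O-silylation of the ester carbonyl and γ-deprotonation), without a strong base that would attack the ynoate.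

Step 8
Reactants: 14 methyl 15-(3-methoxy-5-{[1-methoxy-1,3-bis(trimethylsilyloxy)buta-1,3-dien-2-yl]oxy}phenyl)pentadec-2-ynoate
Product: 17 macrocyclic methyl 3-aryloxy-2,4-dihydroxy-6-alkylbenzoate, via cyclohexadiene cycloadduct 15 (not isolated), via bis(trimethylsilyl) ether 16 (not isolated)
Conditions: syringe-pump addition (24 h) into mesitylene, 165 °C, final ca. 1 mM, N,O-bis(trimethylsilyl)acetamide (5 equiv), Ar, silylated glassware, continued heating; then 1 M HCl, THF, rt
Reagents that add atoms: none
Why: Proposed new method: the electron-rich diene and the electron-poor alkyne should combine in a strongly asynchronous [4+2] process in which the nucleophilic methylene terminus (future C3) attacks the ynoate β-carbon (C4) and the ester-bearing carbon (C5) then closes onto the ketene acetal carbon (C6), after which 15 loses methanol by 1,4-elimination to give arene 16 and the acid work-up removes the silyl groups. The closest known reaction type is the intermolecular thermal Diels–Alder benzannulation of 1-methoxy-1,3-bis(silyloxy)butadienes with open-chain or macrocyclic alk-2-ynoates to 6-alkyl-2,4-dihydroxybenzoates, and what is new is its use as a ring-closing event through a long tether. Ring B closes as the six-membered ring of the cycloadduct, to which both new bonds belong, and the 20-membered ring closes in a type 2 intramolecular mode, because the sixteen-atom tether (O, three ring A carbons, twelve CH2) runs from the internal diene carbon C1 to the alkyne carbon C4 and leaves ring B para-bridged. No stereocentre survives, since the acetal carbon of 15 forms without control and becomes the sp2 carbon C6. Two selectivities are needed: orientation, which the polarity match between diene methylene and β-carbon sets and the strain-free tether permits, and ring closure over chain growth, which the millimolar stationary concentration secures. The silyl donor traps adventitious water and the liberated methanol, which would otherwise protonate unreacted ketene acetal.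

Step 9
Reactants: 17 macrocyclic methyl 3-aryloxy-2,4-dihydroxy-6-alkylbenzoate
Product: 19 ring A O-methyl ether of the target, via carboxylic acid 18 (not isolated)
Conditions: KOH, aq. DMSO, 100 °C, N2; then aq. HCl to pH 1, 90 °C
Reagents that add atoms: potassium hydroxide, [K+].[OH-] (its oxygen stays only in 18)
Why: Saponification of the hindered salicylate-type ester needs hot concentrated base, after which the 2,4-dihydroxybenzoic acid undergoes the easy ipso-protonation and decarboxylation typical of resorcylic acids when warmed in acid.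

Step 10
Reactants: 19 ring A O-methyl ether of the target
Product: 20 CNP0314249.0
Conditions: BBr3 (5 equiv), CH2Cl2, −78 °C to rt; then H2O
Reagents that add atoms: none
Why: In Lewis acid-mediated aryl methyl ether cleavage with BBr3, bromide attacks only the methyl carbon, so the diaryl ether, which offers no sp3 carbon, stays intact.

Compound list
1 | 3-bromo-5-methoxyphenol | COc1cc(O)cc(Br)c1 | starting material
2 | 1-bromo-3-methoxy-5-(methoxymethoxy)benzene | COCOc1cc(Br)cc(OC)c1 | intermediate
3 | 1,12-dibromododecane | BrCCCCCCCCCCCCBr | starting material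
4 | [3-methoxy-5-(methoxymethoxy)phenyl]magnesium bromide (not isolated) | COCOc1cc([Mg]Br)cc(OC)c1 | intermediate
5 | 1-(12-bromododecyl)-3-methoxy-5-(methoxymethoxy)benzene | BrCCCCCCCCCCCCc1cc(OC)cc(OCOC)c1 | intermediate
6 | lithium acetylide–ethane-1,2-diamine complex | [Li+].[C-]#C.NCCN | starting material
7 | 1-methoxy-3-(methoxymethoxy)-5-(tetradec-13-yn-1-yl)benzene | C#CCCCCCCCCCCCCc1cc(OC)cc(OCOC)c1 | intermediate
8 | methyl chloroformate | COC(=O)Cl | starting material
9 | lithium alkynide of 7 (not isolated) | [Li]C#CCCCCCCCCCCCCc1cc(OC)cc(OCOC)c1 | intermediate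
10 | methyl 15-[3-methoxy-5-(methoxymethoxy)phenyl]pentadec-2-ynoate | COC(=O)C#CCCCCCCCCCCCCc1cc(OC)cc(OCOC)c1 | intermediate
11 | methyl 15-(3-hydroxy-5-methoxyphenyl)pentadec-2-ynoate | COC(=O)C#CCCCCCCCCCCCCc1cc(O)cc(OC)c1 | intermediate
12 | methyl 2-chloro-3-oxobutanoate (methyl 2-chloroacetoacetate) | CC(=O)C(Cl)C(=O)OC | starting material
13 | methyl 15-{3-methoxy-5-[(1-methoxy-1,3-dioxobutan-2-yl)oxy]phenyl}pentadec-2-ynoate (racemic, enolisable) | COC(=O)C#CCCCCCCCCCCCCc1cc(OC)cc(OC(C(C)=O)C(=O)OC)c1 | intermediate
14 | methyl 15-(3-methoxy-5-{[1-methoxy-1,3-bis(trimethylsilyloxy)buta-1,3-dien-2-yl]oxy}phenyl)pentadec-2-ynoate (ketene acetal geometry mixed) | COC(=O)C#CCCCCCCCCCCCCc1cc(OC)cc(OC(C(=C)O[Si](C)(C)C)=C(OC)O[Si](C)(C)C)c1 | intermediate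
15 | bridged cyclohexa-1,4-diene cycloadduct, C3 (CH2) and C6 [C(OMe)(OSiMe3)] still sp3 (racemic, not isolated) | COC(=O)C1=C2CC(O[Si](C)(C)C)=C(Oc3cc(OC)cc(CCCCCCCCCCCC2)c3)C1(OC)O[Si](C)(C)C | intermediate
16 | macrocyclic methyl 3-aryloxy-6-alkyl-2,4-bis(trimethylsilyloxy)benzoate (not isolated) | COC(=O)c1c(O[Si](C)(C)C)c2c(O[Si](C)(C)C)cc1CCCCCCCCCCCCc1cc(OC)cc(O2)c1 | intermediate
17 | macrocyclic methyl 3-aryloxy-2,4-dihydroxy-6-alkylbenzoate (20-membered ring; ring B: aryloxy on C1, OH on C2 and C6, chain on C4, CO2Me on C5; ring A: OMe) | COC(=O)c1c(O)c2c(O)cc1CCCCCCCCCCCCc1cc(OC)cc(O2)c1 | intermediate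
18 | carboxylic acid corresponding to 17 (not isolated) | OC(=O)c1c(O)c2c(O)cc1CCCCCCCCCCCCc1cc(OC)cc(O2)c1 | intermediate
19 | ring A O-methyl ether of the target (ring B: C5–H, free OH on C2 and C6) | COc1cc2cc(c1)Oc1c(O)cc(cc1O)CCCCCCCCCCCC2 | intermediate
20 | CNP0314249.0 (20-membered diaryl ether cyclophane; ring A: OH, aryloxy, chain in 1,3,5 relation; ring B: 2,6-dihydroxy, chain para to the ether oxygen) | Oc1cc2cc(c1)Oc1c(O)cc(cc1O)CCCCCCCCCCCC2 | target

Total step count: 10. Longest linear sequence: 10 steps (1 to 20).

Steps most likely to fail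

Step 8. At millimolar concentration the ring closure may be slow. Protodesilylation or silyl migration of the diene, and chain-forming intermolecular cycloaddition, could then take over.
- The fallback uses known chemistry only. It sets out from 2 and returns at 17, and it separates the two ring closures.
- The Grignard reagent 4 made from 2 is coupled (Li2CuCl4 cat., THF) with 10-bromodec-1-ene to 1-(dec-9-en-1-yl)-3-methoxy-5-(methoxymethoxy)benzene F1.
- Catalytic p-TsOH in MeOH releases 3-(dec-9-en-1-yl)-5-methoxyphenol F2.
- Compound 12 with K2CO3 in acetone gives methyl 2-[3-(dec-9-en-1-yl)-5-methoxyphenoxy]-3-oxobutanoate F3.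
- With no ynoate present, the classical sequence Me3SiCl/Et3N then LDA/Me3SiCl at −78 °C gives the untethered 2-aryloxy-1-methoxy-1,3-bis(trimethylsilyloxy)butadiene F4.
- Hex-1-en-5-yne is carboxylated (n-BuLi, then 8) to methyl hept-6-en-2-ynoate F5.
- Heating F4 neat with excess F5 at 140 °C, followed by acid work-up, is the established intermolecular benzannulation. It should give methyl 6-(but-3-en-1-yl)-3-[3-(dec-9-en-1-yl)-5-methoxyphenoxy]-2,4-dihydroxybenzoate F6.
- Ring-closing olefin metathesis (second-generation Grubbs catalyst, CH2Cl2, reflux, 1 mM) closes the 20-membered cycloalkene F7 as an E/Z mixture.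
- H2 over Pd/C saturates F7 to 17.

Step 7. The second (γ) enolisation may stall at the mono-silyl enol ether. The amine–triflate pair may attack or isomerise the ynoate, or the bis-silyl diene may hydrolyse during handling.
- The fallback sets out from 13 and returns at 20. It replaces the C2 silyl ether by a robust methyl enol ether, so only one silicon–oxygen bond has to be made.
- Trimethyl orthoformate and catalytic p-TsOH in MeOH convert 13 into the chromatographically stable methyl 15-{3-[(1,3-dimethoxy-1-oxobut-2-en-2-yl)oxy]-5-methoxyphenyl}pentadec-2-ynoate F8.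
- A single silylation (Me3SiOSO2CF3, Et3N, Et2O) gives the tethered 1,3-dimethoxy-1-(trimethylsilyloxy)butadiene F9.
- The conditions of step 8 should give the macrocyclic methyl 3-aryloxy-2-hydroxy-4-methoxy-6-alkylbenzoate F10.
- KOH, then acid and heat, give the decarboxylated macrocyclic dimethyl ether F11.
- BBr3 cleaves both methyl ethers at once to 20.

Step 6. Under base, conjugate addition of the phenoxide or of the product enolate to the ynoate may compete with substitution, as may retro-Claisen loss of the acetyl group.
- The fallback sets out from 11 and returns at 13. It forms the same C–O bond in neutral medium.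
- Methyl 2-diazo-3-oxobutanoate F12 is made by diazo transfer to methyl acetoacetate with 4-acetamidobenzenesulfonyl azide and Et3N.
- F12 is decomposed with Rh2(OAc)4 (1 mol %) in CH2Cl2 at reflux in the presence of 11.
- Carbenoid O–H insertion into the phenol should give 13 directly. The electron-poor alkyne is a poor partner for the electrophilic carbenoid.

Further compounds
F1 | step 8 | 1-(dec-9-en-1-yl)-3-methoxy-5-(methoxymethoxy)benzene | C=CCCCCCCCCc1cc(OC)cc(OCOC)c1
F2 | step 8 | 3-(dec-9-en-1-yl)-5-methoxyphenol | C=CCCCCCCCCc1cc(O)cc(OC)c1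
F3 | step 8 | methyl 2-[3-(dec-9-en-1-yl)-5-methoxyphenoxy]-3-oxobutanoate | C=CCCCCCCCCc1cc(OC)cc(OC(C(C)=O)C(=O)OC)c1
F4 | step 8 | 2-[3-(dec-9-en-1-yl)-5-methoxyphenoxy]-1-methoxy-1,3-bis(trimethylsilyloxy)buta-1,3-diene | C=CCCCCCCCCc1cc(OC)cc(OC(C(=C)O[Si](C)(C)C)=C(OC)O[Si](C)(C)C)c1
F5 | step 8 | methyl hept-6-en-2-ynoate | COC(=O)C#CCCC=C
F6 | step 8 | methyl 6-(but-3-en-1-yl)-3-[3-(dec-9-en-1-yl)-5-methoxyphenoxy]-2,4-dihydroxybenzoate | COC(=O)c1c(O)c(Oc2cc(OC)cc(CCCCCCCCC=C)c2)c(O)cc1CCC=C
F7 | step 8 | 20-membered cycloalkene from ring-closing metathesis of F6 (E/Z mixture) | COC(=O)c1c(O)c2c(O)cc1CCC=CCCCCCCCCc1cc(OC)cc(O2)c1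
F8 | step 7 | methyl 15-{3-[(1,3-dimethoxy-1-oxobut-2-en-2-yl)oxy]-5-methoxyphenyl}pentadec-2-ynoate | COC(=O)C#CCCCCCCCCCCCCc1cc(OC)cc(OC(C(=O)OC)=C(C)OC)c1
F9 | step 7 | methyl 15-(3-{[1,3-dimethoxy-1-(trimethylsilyloxy)buta-1,3-dien-2-yl]oxy}-5-methoxyphenyl)pentadec-2-ynoate | COC(=O)C#CCCCCCCCCCCCCc1cc(OC)cc(OC(C(=C)OC)=C(OC)O[Si](C)(C)C)c1
F10 | step 7 | macrocyclic methyl 3-aryloxy-2-hydroxy-4-methoxy-6-alkylbenzoate | COC(=O)c1c(O)c2c(OC)cc1CCCCCCCCCCCCc1cc(OC)cc(O2)c1
F11 | step 7 | decarboxylated macrocyclic dimethyl ether (OMe on ring A and on C2 of ring B) | COc1cc2cc(c1)Oc1c(O)cc(cc1OC)CCCCCCCCCCCC2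
F12 | step 6 | methyl 2-diazo-3-oxobutanoate | COC(=O)C(=[N+]=[N-])C(C)=O
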